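## Retrosynthetic overview

- Prostanoid numbering is used (ester carbon C1, ring C8–C12, carbinol C12, lower chain C13–C20). The target is traced back to its 12-O-silyl ether, then to 2-chloro-4-hydroxy-4-[(Z)-oct-2-enyl]cyclopent-2-enone plus methyl (Z)-7-oxohept-5-enoate by aldol addition and dehydration at C8 (C7–C8 bond; 5Z carried in, 7E from E1cB).
- The cyclopentenone, the only ring, is closed in one operation by a Brook-rearrangement-mediated anionic [3+2] annulation. The three-carbon unit C9–C10–C11 is a 2-chloro-3-(phenylthio)acryloylsilane, and the two-carbon unit C8/C12 is the regiodefined lithium enolate of (Z)-dec-4-en-2-one; they are joined through C8–C9 and C11–C12.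
- Enabling feature: in the ring the C9 carbonyl oxygen and the C12 tertiary hydroxyl are 1,3-related through C8 (an aldol-type pattern), and C9–C10–C11 is an α,β-unsaturated acyl unit. C12–OH can therefore come from a methyl-ketone carbonyl and C9=O from an acylsilane carbonyl. A temporary phenylthio group on C11 carries the carbanion and later leaves to restore C10=C11, with chlorine already on C10.
- Fragments: the acylsilane from ethyl vinyl ether (4 steps); the enolate precursor from pentylmagnesium bromide, acetylene and 2,3-dibromopropene (2 steps, sets 14Z); the enal from hex-5-ynoic acid (4 steps, sets 5Z).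
- Assumption: no enantioselective variant of the annulation is relied on, so C12 is formed as a racemate in the key step and the 12R series is taken by chromatography on a chiral phase right after the enone is unveiled.

Key step: step 7

## Route

Step 1
Reactants: 1 ethyl vinyl ether
Product: 4 1-[tert-butyl(dimethyl)silyl]ethan-1-one, via 1-ethoxyvinyllithium 2 (not isolated), via tert-butyl(1-ethoxyethenyl)dimethylsilane 3 (not isolated)
Conditions: t-BuLi, THF, −78 to 0 °C; t-BuMe2SiCl, −78 °C to rt; 1 M HCl, acetone, rt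
Reagents that add atoms: tert-butyl(chloro)dimethylsilane CC(C)(C)[Si](C)(C)Cl; water O
Why: α-Lithiation of the vinyl ether, C-silylation and acid hydrolysis of the silyl enol ether is the standard acyl-anion-equivalent route to acylsilanes, and no stereocentre is formed.

Step 2
Reactants: 4 1-[tert-butyl(dimethyl)silyl]ethan-1-one
Product: 5 (E)-1-[tert-butyl(dimethyl)silyl]-3-(dimethylamino)prop-2-en-1-one
Conditions: Me2NCH(OMe)2 (neat), 90 °C
Reagents that add atoms: N,N-dimethylformamide dimethyl acetal COC(OC)N(C)C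
Why: Condensation of the acidic acetyl methyl group with the amide acetal (enaminone formation) installs the future C11 as a β-aminovinyl carbon, the E geometry being the thermodynamic one.

Step 3
Reactants: 5 (E)-1-[tert-butyl(dimethyl)silyl]-3-(dimethylamino)prop-2-en-1-one
Product: 6 (E)-1-[tert-butyl(dimethyl)silyl]-3-(phenylsulfanyl)prop-2-en-1-one
Conditions: PhSH, CF3CO2H, CH2Cl2, 0 °C to rt
Reagents that add atoms: thiophenol Sc1ccccc1
Why: Acid-promoted conjugate addition–elimination exchanges dimethylamine for the phenylthio group, which is the carbanion-stabilising and later leaving group needed on C11.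

Step 4
Reactants: 6 (E)-1-[tert-butyl(dimethyl)silyl]-3-(phenylsulfanyl)prop-2-en-1-one
Product: 7 (Z)-1-[tert-butyl(dimethyl)silyl]-2-chloro-3-(phenylsulfanyl)prop-2-en-1-one
Conditions: N-chlorosuccinimide, CH2Cl2, 0 °C to rt
Reagents that add atoms: N-chlorosuccinimide ClN1C(=O)CCC1=O
Why: C10 is the nucleophilic β-carbon of the vinyl sulfide in this push–pull alkene, so electrophilic chlorination with loss of the C10 proton should give the 2-chloro compound; the alkene geometry is of no consequence because C11 becomes sp2 again in step 8.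

Step 5
Reactants: 8 n-pentylmagnesium bromide
Product: 10 (4Z)-2-bromodeca-1,4-diene, via (Z)-hept-1-enylcopper 9 (not isolated)
Conditions: CuBr·SMe2 (1 equiv), Et2O/Me2S, −45 °C; HC≡CH, −25 °C; 2,3-dibromopropene, THF, −25 to 0 °C
Reagents that add atoms: acetylene C#C; 2,3-dibromopropene C=C(Br)CBr
Why: syn-Carbocupration of acetylene gives the (Z)-alkenylcopper, which is alkylated with retention, so the C14=C15 Z-alkene is set here; SN2 and SN2′ attack on 2,3-dibromopropene lead to the same product.

Step 6
Reactants: 10 (4Z)-2-bromodeca-1,4-diene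
Product: 12 [(4Z)-deca-1,4-dien-2-yl]oxy(trimethyl)silane, via (4Z)-deca-1,4-dien-2-yllithium 11 (not isolated)
Conditions: t-BuLi (2 equiv), Et2O, −78 °C; Me3SiOOSiMe3, −78 to 0 °C; non-aqueous work-up, distillation
Reagents that add atoms: bis(trimethylsilyl) peroxide C[Si](C)(C)OO[Si](C)(C)C
Why: Bromine–lithium exchange followed by electrophilic oxygen transfer from the silyl peroxide places the silyl enol ether at the carbon that carried bromine, which fixes the enolate on the C8 side and avoids deprotonation of the doubly activated C13 methylene.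

Step 7
Reactants: 12 [(4Z)-deca-1,4-dien-2-yl]oxy(trimethyl)silane; 7 (Z)-1-[tert-butyl(dimethyl)silyl]-2-chloro-3-(phenylsulfanyl)prop-2-en-1-one
Product: 16 4-{[tert-butyl(dimethyl)silyl]oxy}-3-chloro-1-[(Z)-oct-2-en-1-yl]-2-(phenylsulfanyl)cyclopent-3-en-1-ol (racemic; both C2 epimers), via lithium (4Z)-deca-1,4-dien-2-olate 13 (not isolated), via acylsilane 1,2-adduct lithium alkoxide 14 (not isolated), via lithium 2-siloxy-2-vinylcyclopropan-1-olate 15 (not isolated)
Conditions: MeLi (1.0 equiv), THF, 0 °C to rt; cool to −80 °C, add 7; −80 to −30 °C; AcOH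
Reagents that add atoms: none
Why: The lithium enolate adds through its CH2 terminus (C8) to the acylsilane carbonyl (C9), and the α-silyl alkoxide undergoes a 1,2-Brook rearrangement (silyl shift from C9 to O) that releases a siloxy-substituted allyl anion over C9–C10–C11, stabilised by sulfur, which is captured by the tethered ketone carbon C12. The closest known reaction type is the Brook-rearrangement-mediated [3+2] annulation of β-heteroatom-substituted acryloylsilanes with lithium enolates of methyl ketones, applied here to a partner that carries an additional α-chlorine. The cyclopentene ring is closed in two stages, a 3-exo-trig attack of the C9 carbanion on the C12 carbonyl to a 2-vinylcyclopropanolate and then an oxyanion-accelerated vinylcyclopropane-to-cyclopentene 1,3-shift that moves C12 from C9 to C11, so the net new bonds are C8–C9 and C11–C12. C12 is formed as a racemate because neither partner is chiral, and the sulfur-bearing C11 centre forms as a mixture that is erased in step 8; the required antipode is taken in step 9. The step needs 1,2-addition instead of conjugate addition–elimination and ring closure faster than chloride loss or proton transfer from C13. The phenylthio group deactivates C11 towards Michael attack, the C10–Cl bond lies in the nodal plane of the allyl anion so that its σ* orbital cannot accept the charge, and the low temperature keeps the regiodefined enolate from equilibrating.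

Step 8
Reactants: 16 4-{[tert-butyl(dimethyl)silyl]oxy}-3-chloro-1-[(Z)-oct-2-en-1-yl]-2-(phenylsulfanyl)cyclopent-3-en-1-ol
Product: 18 rac-2-chloro-4-hydroxy-4-[(Z)-oct-2-en-1-yl]cyclopent-2-en-1-one, via tetrabutylammonium α-chloro enolate 17 (not isolated)
Conditions: n-Bu4NF (1.05 equiv), MeI (3 equiv), THF, −40 to 0 °C; pH 7 buffer
Reagents that add atoms: none
Why: Fluoride cleaves the enol silyl ether to the α-chloro enolate, which expels thiophenoxide from C11 (E1cB) to unveil the 2-chloroenone, and methyl iodide captures the thiolate so that it cannot add back.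

Step 9
Reactants: 18 rac-2-chloro-4-hydroxy-4-[(Z)-oct-2-en-1-yl]cyclopent-2-en-1-one
Product: 19 (S)-2-chloro-4-hydroxy-4-[(Z)-oct-2-en-1-yl]cyclopent-2-en-1-one (spatial arrangement of 12R in the target; the letter is S here because C8 is still CH2)
Conditions: preparative supercritical-fluid chromatography, amylose tris(3,5-dimethylphenylcarbamate) stationary phase, CO2/i-PrOH
Reagents that add atoms: none
Why: The enantiomers of this hydrogen-bond-donating hydroxy enone should separate on a polysaccharide chiral phase, which fixes the C12 configuration; the absolute configuration of the retained antipode is to be confirmed by circular dichroism before it is carried on.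

Step 10
Reactants: 19 (S)-2-chloro-4-hydroxy-4-[(Z)-oct-2-en-1-yl]cyclopent-2-en-1-one
Product: 20 (S)-2-chloro-4-[(Z)-oct-2-en-1-yl]-4-[(trimethylsilyl)oxy]cyclopent-2-en-1-one
Conditions: N-(trimethylsilyl)imidazole, CH2Cl2, rt
Reagents that add atoms: N-(trimethylsilyl)imidazole C[Si](C)(C)n1ccnc1
Why: The silylimidazole silylates the hindered tertiary alcohol under neutral conditions without enolising the ketone, and the ether blocks retro-aldol opening of the β-hydroxy ketone in step 15.

Step 11
Reactants: 21 hex-5-ynoic acid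
Product: 23 7-hydroxyhept-5-ynoic acid, via dilithium hex-5-ynoate acetylide 22 (not isolated)
Conditions: n-BuLi (2.1 equiv), THF, −78 to 0 °C; (CH2O)n, 0 °C to rt; aq HCl
Reagents that add atoms: formaldehyde (as paraformaldehyde) C=O
Why: The carboxylate–acetylide dianion is hydroxymethylated at the acetylide carbon by formaldehyde (alkynylation of an aldehyde), which supplies C7.

Step 12
Reactants: 23 7-hydroxyhept-5-ynoic acid
Product: 24 methyl 7-hydroxyhept-5-ynoate
Conditions: MeOH, cat. H2SO4, rt
Reagents that add atoms: methanol CO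
Why: Fischer esterification of the acid, to which the propargylic alcohol is inert.

Step 13
Reactants: 24 methyl 7-hydroxyhept-5-ynoate
Product: 25 methyl (Z)-7-hydroxyhept-5-enoate
Conditions: H2 (1 atm), Pd/CaCO3 poisoned with Pb(OAc)2 (Lindlar catalyst), quinoline, EtOAc, rt
Reagents that add atoms: none
Why: Lindlar semihydrogenation delivers hydrogen syn to the alkyne and so sets the C5=C6 Z-alkene.

Step 14
Reactants: 25 methyl (Z)-7-hydroxyhept-5-enoate
Product: 26 methyl (Z)-7-oxohept-5-enoate
Conditions: Dess–Martin periodinane, NaHCO3, CH2Cl2, 0 °C; used at once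
Reagents that add atoms: none
Why: Buffered Dess–Martin oxidation of the allylic alcohol at low temperature should give the (Z)-enal without the acid or base that would isomerise it.

Step 15
Reactants: 20 (S)-2-chloro-4-[(Z)-oct-2-en-1-yl]-4-[(trimethylsilyl)oxy]cyclopent-2-en-1-one; 26 methyl (Z)-7-oxohept-5-enoate
Product: 28 methyl (Z)-7-{3-chloro-2-oxo-5-[(Z)-oct-2-en-1-yl]-5-[(trimethylsilyl)oxy]cyclopent-3-en-1-yl}-7-hydroxyhept-5-enoate (C12 as in 20; mixture of C7/C8 epimers), via lithium cross-conjugated dienolate 27 (not isolated)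
Conditions: LDA (1.1 equiv), THF, −78 °C; 26, −78 °C; AcOH, −78 °C
Reagents that add atoms: none
Why: Kinetic deprotonation can occur only at C8 because C12 is quaternary, and the enolate adds 1,2 to the enal (aldol addition); the new C7 and C8 centres are removed in step 16 and C12 is not touched.

Step 16
Reactants: 28 aldol adducts
Product: 30 methyl (5Z,7E,14Z)-10-chloro-9-oxo-12-[(trimethylsilyl)oxy]prosta-5,7,10,14-tetraenoate (12R), via C7 acetate 29 (not isolated)
Conditions: Ac2O, DMAP, Et3N, CH2Cl2, 0 °C to rt, in the dark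
Reagents that add atoms: none
Why: Acetylation of the aldol hydroxyl and E1cB loss of acetate should give the cross-conjugated dienone, the 7E isomer being favoured as in aldol condensations of cyclopentanones because the chain lies anti to the C9 carbonyl.

Step 17
Reactants: 30 12-O-trimethylsilyl chlorovulone I
Product: 31 chlorovulone I
Conditions: AcOH/THF/H2O (3:1:1), rt, in the dark
Reagents that add atoms: none
Why: The tertiary trimethylsilyl ether is hydrolysed by mild aqueous acid, under which the dienone and the Z-alkenes should survive.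

## Compound list

1 | ethyl vinyl ether | C=COCC | starting material
2 | 1-ethoxyvinyllithium | [Li]C(=C)OCC | intermediate
3 | tert-butyl(1-ethoxyethenyl)dimethylsilane | C=C(OCC)[Si](C)(C)C(C)(C)C | intermediate
4 | 1-[tert-butyl(dimethyl)silyl]ethan-1-one | CC(=O)[Si](C)(C)C(C)(C)C | intermediate
5 | (E)-1-[tert-butyl(dimethyl)silyl]-3-(dimethylamino)prop-2-en-1-one | CN(C)/C=C/C(=O)[Si](C)(C)C(C)(C)C | intermediate
6 | (E)-1-[tert-butyl(dimethyl)silyl]-3-(phenylsulfanyl)prop-2-en-1-one | O=C(/C=C/Sc1ccccc1)[Si](C)(C)C(C)(C)C | intermediate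
7 | (Z)-1-[tert-butyl(dimethyl)silyl]-2-chloro-3-(phenylsulfanyl)prop-2-en-1-one | O=C(/C(Cl)=C/Sc1ccccc1)[Si](C)(C)C(C)(C)C | intermediate
8 | n-pentylmagnesium bromide | CCCCC[Mg]Br | starting material
9 | (Z)-hept-1-enylcopper | CCCCC/C=C\[Cu] | intermediate
10 | (4Z)-2-bromodeca-1,4-diene | C=C(Br)C/C=C\CCCCC | intermediate
11 | (4Z)-deca-1,4-dien-2-yllithium | [Li]C(=C)C/C=C\CCCCC | intermediate
12 | [(4Z)-deca-1,4-dien-2-yl]oxy(trimethyl)silane | C=C(O[Si](C)(C)C)C/C=C\CCCCC | intermediate
13 | lithium (4Z)-deca-1,4-dien-2-olate | [Li+].[O-]C(=C)C/C=C\CCCCC | intermediate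
14 | lithium (1Z,7Z)-3-[tert-butyl(dimethyl)silyl]-2-chloro-5-oxo-1-(phenylsulfanyl)trideca-1,7-dien-3-olate (racemic) | [Li+].CCCCC/C=C\CC(=O)CC([O-])([Si](C)(C)C(C)(C)C)/C(Cl)=C/Sc1ccccc1 | intermediate
15 | lithium 2-{[tert-butyl(dimethyl)silyl]oxy}-2-[(Z)-1-chloro-2-(phenylsulfanyl)ethenyl]-1-[(Z)-oct-2-en-1-yl]cyclopropan-1-olate (racemic) | [Li+].CCCCC/C=C\CC1([O-])CC1(O[Si](C)(C)C(C)(C)C)/C(Cl)=C/Sc1ccccc1 | intermediate
16 | 4-{[tert-butyl(dimethyl)silyl]oxy}-3-chloro-1-[(Z)-oct-2-en-1-yl]-2-(phenylsulfanyl)cyclopent-3-en-1-ol (racemic, both C2 epimers) | CCCCC/C=C\CC1(O)CC(O[Si](C)(C)C(C)(C)C)=C(Cl)C1Sc1ccccc1 | intermediate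
17 | tetrabutylammonium 2-chloro-4-hydroxy-4-[(Z)-oct-2-en-1-yl]-3-(phenylsulfanyl)cyclopent-1-en-1-olate (racemic) | CCCC[N+](CCCC)(CCCC)CCCC.CCCCC/C=C\CC1(O)CC([O-])=C(Cl)C1Sc1ccccc1 | intermediate
18 | rac-2-chloro-4-hydroxy-4-[(Z)-oct-2-en-1-yl]cyclopent-2-en-1-one | CCCCC/C=C\CC1(O)CC(=O)C(Cl)=C1 | intermediate
19 | (S)-2-chloro-4-hydroxy-4-[(Z)-oct-2-en-1-yl]cyclopent-2-en-1-one | CCCCC/C=C\C[C@@]1(O)C=C(Cl)C(=O)C1 | intermediate
20 | (S)-2-chloro-4-[(Z)-oct-2-en-1-yl]-4-[(trimethylsilyl)oxy]cyclopent-2-en-1-one | CCCCC/C=C\C[C@@]1(O[Si](C)(C)C)C=C(Cl)C(=O)C1 | intermediate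
21 | hex-5-ynoic acid | OC(=O)CCCC#C | starting material
22 | dilithium hex-5-ynoate acetylide | [Li+].[Li+].[O-]C(=O)CCCC#[C-] | intermediate
23 | 7-hydroxyhept-5-ynoic acid | OC(=O)CCCC#CCO | intermediate
24 | methyl 7-hydroxyhept-5-ynoate | COC(=O)CCCC#CCO | intermediate
25 | methyl (Z)-7-hydroxyhept-5-enoate | COC(=O)CCC/C=C\CO | intermediate
26 | methyl (Z)-7-oxohept-5-enoate | COC(=O)CCC/C=C\C=O | intermediate
27 | lithium (S)-2-chloro-4-[(Z)-oct-2-en-1-yl]-4-[(trimethylsilyl)oxy]cyclopenta-1,5-dien-1-olate | [Li+].CCCCC/C=C\C[C@@]1(O[Si](C)(C)C)C=C(Cl)C([O-])=C1 | intermediate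
28 | methyl (Z)-7-{3-chloro-2-oxo-5-[(Z)-oct-2-en-1-yl]-5-[(trimethylsilyl)oxy]cyclopent-3-en-1-yl}-7-hydroxyhept-5-enoate (C12 fixed, C7/C8 epimers) | CCCCC/C=C\C[C@@]1(O[Si](C)(C)C)C=C(Cl)C(=O)C1C(O)/C=C\CCCC(=O)OC | intermediate
29 | C7 acetate of 28 | CCCCC/C=C\C[C@@]1(O[Si](C)(C)C)C=C(Cl)C(=O)C1C(OC(C)=O)/C=C\CCCC(=O)OC | intermediate
30 | methyl (5Z,7E,12R,14Z)-10-chloro-9-oxo-12-[(trimethylsilyl)oxy]prosta-5,7,10,14-tetraenoate | CCCCC/C=C\C[C@@]1(O[Si](C)(C)C)C=C(Cl)C(=O)/C1=C/C=C\CCCC(=O)OC | intermediate
31 | chlorovulone I, methyl (5Z,7E,12R,14Z)-10-chloro-12-hydroxy-9-oxoprosta-5,7,10,14-tetraenoate | CCCCC/C=C\C[C@@]1(O)C=C(Cl)C(=O)/C1=C/C=C\CCCC(=O)OC | target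

## Step count and risks

Total steps: 17. Longest linear sequence: 11 (steps 1–4, 7–10, 15–17).

**Step 7.** The ring closure may be outrun by loss of chloride from the Brook-generated carbanion (allene formation), by proton transfer from the doubly activated C13 methylene to the carbanion, or by conjugate addition–elimination of the enolate at C11. The fallback sets out from 8 and comes back at 18. The alkenylcopper 9, made from 8 as in step 5, would be alkylated with 5-(chloromethyl)furfural to give 5-[(Z)-oct-2-en-1-yl]furan-2-carbaldehyde F1. NaBH4 in MeOH would give {5-[(Z)-oct-2-en-1-yl]furan-2-yl}methanol F2. A Piancatelli rearrangement (H2O/acetone, pH 4, ZnCl2, 80 °C) would give rac-4-hydroxy-4-[(Z)-oct-2-en-1-yl]cyclopent-2-en-1-one F3. Nucleophilic epoxidation (H2O2, NaOH, MeOH, 0 °C) would give rac-4-hydroxy-4-[(Z)-oct-2-en-1-yl]-6-oxabicyclo[3.1.0]hexan-2-one F4. HCl in THF would open the epoxide at the α-carbon, and loss of the β-hydroxyl would give 18.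

**Step 6.** The vinyllithium may be C-silylated by the peroxide instead of oxygenated, or may isomerise by a 1,3-proton shift to a pentadienyl anion. The fallback sets out from 8 and comes back at 13. The alkenylcopper 9 would be alkylated with 3-bromo-1-(trimethylsilyl)prop-1-yne to give trimethyl[(Z)-dec-4-en-1-yn-1-yl]silane F5. K2CO3 in MeOH would give (Z)-dec-4-en-1-yne F6. Markovnikov addition of AcOH ([RuCl2(p-cymene)]2, P(2-furyl)3, Na2CO3, toluene, 50 °C) would give (4Z)-deca-1,4-dien-2-yl acetate F7. Two equivalents of MeLi (THF, 0 °C) would cleave this enol ester to the same lithium enolate 13.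

**Step 15.** The (Z)-enal may isomerise to the E form under the basic conditions, or the 5Z geometry may be lost during addition and elimination. The fallback sets out from 24 and comes back at 30. Dess–Martin oxidation of 24 would give methyl 7-oxohept-5-ynoate F8. Aldol addition of enolate 27 to it would give the propargylic aldol methyl 7-{3-chloro-2-oxo-5-[(Z)-oct-2-en-1-yl]-5-[(trimethylsilyl)oxy]cyclopent-3-en-1-yl}-7-hydroxyhept-5-ynoate F9. Ac2O, DMAP and Et3N would give the 7E enynone methyl (7E,12R,14Z)-10-chloro-9-oxo-12-[(trimethylsilyl)oxy]prosta-7,10,14-trien-5-ynoate F10. Semihydrogenation over Pd/CaCO3 poisoned with Pb(OAc)2 with quinoline would set 5Z after the dienone is in place and give 30.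

Further compounds
F1 | step 7 | 5-[(Z)-oct-2-en-1-yl]furan-2-carbaldehyde | CCCCC/C=C\Cc1ccc(C=O)o1
F2 | step 7 | {5-[(Z)-oct-2-en-1-yl]furan-2-yl}methanol | CCCCC/C=C\Cc1ccc(CO)o1
F3 | step 7 | rac-4-hydroxy-4-[(Z)-oct-2-en-1-yl]cyclopent-2-en-1-one | CCCCC/C=C\CC1(O)CC(=O)C=C1
F4 | step 7 | rac-4-hydroxy-4-[(Z)-oct-2-en-1-yl]-6-oxabicyclo[3.1.0]hexan-2-one | CCCCC/C=C\CC1(O)CC(=O)C2OC21
F5 | step 6 | trimethyl[(Z)-dec-4-en-1-yn-1-yl]silane | CCCCC/C=C\CC#C[Si](C)(C)C
F6 | step 6 | (Z)-dec-4-en-1-yne | CCCCC/C=C\CC#C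
F7 | step 6 | (4Z)-deca-1,4-dien-2-yl acetate | CCCCC/C=C\CC(=C)OC(C)=O
F8 | step 15 | methyl 7-oxohept-5-ynoate | COC(=O)CCCC#CC=O
F9 | step 15 | methyl 7-{3-chloro-2-oxo-5-[(Z)-oct-2-en-1-yl]-5-[(trimethylsilyl)oxy]cyclopent-3-en-1-yl}-7-hydroxyhept-5-ynoate | CCCCC/C=C\C[C@@]1(O[Si](C)(C)C)C=C(Cl)C(=O)C1C(O)C#CCCCC(=O)OC
F10 | step 15 | methyl (7E,12R,14Z)-10-chloro-9-oxo-12-[(trimethylsilyl)oxy]prosta-7,10,14-trien-5-ynoate | CCCCC/C=C\C[C@@]1(O[Si](C)(C)C)C=C(Cl)C(=O)/C1=C/C#CCCCC(=O)OC
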